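**Retrosynthetic overview**

1. Feature: ring B (C5–C6–C7–C8–C9–C10) holds C7 with its isopropenyl group next to the C8 ketone, a β,γ-unsaturated ketone that epimerises and conjugates easily. A 2-isopropenyl carbinol is the product pattern of a carbonyl-ene reaction, so C7–C8 is cut to a C8 aldehyde on C10 and a prenyl group on C5, and C8 stays a carbinol until a buffered oxidation.
2. After the ring closure: C8 oxidation, hydroxylation of the kinetic C9 enolate, O9 silylation, release of O3, acylation with (2E,5R)-5-(angeloyloxy)hex-2-enoic acid (made from (R)-pent-4-en-2-ol, angelic acid and acrylic acid by esterification and cross-metathesis), desilylation.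
3. Ring A (C1–C2–C3–C4–C5–C10) comes first, from an enantioselective endo Diels–Alder reaction of tiglaldehyde with a (1E,3E)-1-silyl-4-alkylbutadiene that sets C3, C4, C5 and C10 together. The C3–Si bond is later oxidised with retention to the 3α-oxygen, so no allylic oxidation or ketone reduction is needed.
4. The C5 formyl group is grown into the prenyl group (methoxymethylene Wittig, hydrolysis, isopropylidene Wittig) and the C10 silyloxyethyl arm becomes the C8 aldehyde.
5. Ring order: ring A by cycloaddition (step 5), then ring B by the ene closure (step 13).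

Key step: step 13

Remark on convention: atoms carry eremophilane numbers and α/β refer to the drawing in which the C5 methyl is β; the target is then 3α-acyloxy, 4β-Me, 5β-Me, 7β-isopropenyl, 8-oxo, 9β-OH, 10β-H (cis-decalin).

Assumption: the (R)-oxazaborolidinium catalyst is taken to expose the Cα-Si face of s-trans tiglaldehyde (formyl C–H···O binding model for 2-substituted enals); if the adduct proved antipodal, the (S)-catalyst would be used with no other change.

Abbreviations: TBDPS = tert-butyldiphenylsilyl, TES = triethylsilyl, TBS = tert-butyldimethylsilyl, Bn = benzyl, dvds = 1,3-divinyl-1,1,3,3-tetramethyldisiloxane.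

**Route**

Step 1
Reactants: 1 but-3-yn-1-ol
Product: 2 tert-butyl(but-3-yn-1-yloxy)diphenylsilane
Conditions: t-BuPh2SiCl, imidazole, CH2Cl2, 0 °C → rt
Reagents that add atoms: tert-butyl(chloro)diphenylsilane, CC(C)(C)[Si](Cl)(c1ccccc1)c1ccccc1
Why: Silylation of a primary alcohol with a silyl chloride and imidazole is routine, and the TBDPS ether is chosen because it should survive the later Lewis-acid and aqueous-acid steps yet fall to fluoride in step 10.

Step 2
Reactants: 2 tert-butyl(but-3-yn-1-yloxy)diphenylsilane
Product: 4 (E)-tert-butyl[(4-iodobut-3-en-1-yl)oxy]diphenylsilane, via alkenylzirconocene 3 (not isolated)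
Conditions: Cp2Zr(H)Cl, THF, rt; then I2, 0 °C
Reagents that add atoms: iodine, [I][I]
Why: Hydrozirconation adds Zr–H syn and anti-Markovnikov across the terminal alkyne and iodinolysis of the C–Zr bond proceeds with retention, so the E-alkenyl iodide should result.

Step 3
Reactants: 4 (E)-tert-butyl[(4-iodobut-3-en-1-yl)oxy]diphenylsilane
Product: 5 (E)-tert-butyl(hex-3-en-5-yn-1-yloxy)diphenylsilane
Conditions: HC≡CMgBr, ZnBr2, THF, 0 °C; then 4, Pd(PPh3)4 (5 mol%), rt
Reagents that add atoms: ethynylmagnesium bromide, C#C[Mg]Br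
Why: Negishi coupling of the alkenyl iodide with ethynylzinc bromide under zerovalent palladium catalysis retains the E geometry and gives the terminal enyne directly, without an alkyne protecting group.

Step 4
Reactants: 5 (E)-tert-butyl(hex-3-en-5-yn-1-yloxy)diphenylsilane
Product: 6 benzyl[(1E,3E)-6-(tert-butyldiphenylsilyloxy)hexa-1,3-dien-1-yl]dimethylsilane
Conditions: BnMe2SiH (1.1 equiv), Pt2(dvds)3 (0.5 mol%), P(t-Bu)3, THF, rt
Reagents that add atoms: benzyldimethylsilane, C[SiH](C)Cc1ccccc1
Why: Platinum-catalysed hydrosilylation of a terminal alkyne with a bulky phosphine is a syn, β-selective addition that puts silicon on the terminal carbon with E geometry, and the alkyne reacts ahead of the conjugated alkene.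

Step 5
Reactants: 6 benzyl[(1E,3E)-6-(tert-butyldiphenylsilyloxy)hexa-1,3-dien-1-yl]dimethylsilane; 7 tiglaldehyde
Product: 8 Diels–Alder aldehyde (ring A cyclohex-1-ene: 3α-SiMe2Bn; 4β-Me; 5β-Me; 5α-CHO; 10α-CH2CH2OTBDPS)
Conditions: 7 (3 equiv), (R)-3,3-diphenyl-1-(o-tolyl)tetrahydro-1H,3H-pyrrolo[1,2-c][1,3,2]oxazaborole (20 mol%), HN(SO2CF3)2 (17 mol%), CH2Cl2, −78 → −20 °C
Reagents that add atoms: none
Why: In this oxazaborolidinium-catalysed enantioselective Diels–Alder reaction the alkyl-bearing diene terminus bonds to the formyl-bearing Cα and the silyl-bearing terminus to Cβ (alkyl donation and β-silyl stabilisation both favour this), the endo transition state puts CHO cis to the C10 arm and to silicon, the E,E-diene and E-enal geometries make Si/arm cis and the two methyls cis, and diene approach to the Cα-Si face of the bound enal fixes the absolute configuration of C3, C4, C5 and C10.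

Step 6
Reactants: 8 Diels–Alder aldehyde
Product: 9 saturated ring A aldehyde (3α-SiMe2Bn; 4β-Me; 5β-Me; 5α-CHO; 10α-CH2CH2OTBDPS)
Conditions: H2 (1 atm), 5% Pt/C, EtOAc, rt
Reagents that add atoms: none
Why: Heterogeneous hydrogenation saturates the only C=C bond, platinum being preferred to palladium to suppress migration of the allylsilane double bond, while the aldehyde, the benzyl–silicon bond and the silyl ether are expected to be inert.

Step 7
Reactants: 9 saturated ring A aldehyde
Product: 10 methyl enol ether (C5–CH=CH–OMe; E/Z mixture)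
Conditions: MeOCH2PPh3Cl, KN(SiMe3)2, THF, 0 °C; then 9, 0 °C → rt
Reagents that add atoms: (methoxymethyl)triphenylphosphonium chloride, [Cl-].COC[P+](c1ccccc1)(c1ccccc1)c1ccccc1
Why: Wittig methoxymethylenation with the small, reactive alkoxy ylide is the standard one-carbon homologation of neopentyl aldehydes, and the E/Z ratio of the enol ether is irrelevant.

Step 8
Reactants: 10 methyl enol ether
Product: 11 homologated aldehyde (C5–CH2–CHO)
Conditions: 2 M aqueous HCl, THF, rt
Reagents that add atoms: water, O
Why: Acid hydrolysis of the enol ether (C-protonation, hydration of the oxocarbenium ion, loss of methanol) should unveil the aldehyde, while the primary TBDPS ether and the C–Si bond tolerate dilute acid.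

Step 9
Reactants: 11 homologated aldehyde
Product: 12 prenyl compound (C5–CH2–CH=CMe2; 3α-SiMe2Bn; 10α-CH2CH2OTBDPS)
Conditions: i-PrPPh3I, n-BuLi, THF, 0 °C; then 11, −78 °C → rt
Reagents that add atoms: isopropyltriphenylphosphonium iodide, [I-].CC(C)[P+](c1ccccc1)(c1ccccc1)c1ccccc1
Why: Wittig olefination of the unhindered CH2–CHO group with the non-stabilised isopropylidene ylide gives the trisubstituted prenyl alkene, for which no E/Z question arises.

Step 10
Reactants: 12 prenyl compound
Product: 14 diol (3α-OH; 10α-CH2CH2OH; C5 prenyl), via fluorosilane 13 (not isolated)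
Conditions: Bu4NF (5 equiv), THF, 0 °C → rt; then KHCO3, 30% aqueous H2O2, MeOH, 40 °C
Reagents that add atoms: hydrogen peroxide, OO
Why: In this Tamao–Fleming oxidation fluoride cleaves the benzyl–silicon bond (and the silyl ether), and the peroxide adduct of the resulting fluorosilane undergoes 1,2-migration of C3 from silicon to oxygen with retention, so 3α-Si becomes 3α-OH while basic peroxide leaves the isolated trisubstituted alkene alone.

Step 11
Reactants: 14 diol
Product: 15 hydroxy aldehyde (3α-OH; 10α-CH2CHO; C5 prenyl)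
Conditions: TEMPO (10 mol%), PhI(OAc)2 (1.1 equiv), CH2Cl2, rt
Reagents that add atoms: none
Why: Oxoammonium (TEMPO) oxidation with PhI(OAc)2 as terminal oxidant is selective for the unhindered primary alcohol over the secondary C3 alcohol, stops at the aldehyde and does not touch the alkene.

Step 12
Reactants: 15 hydroxy aldehyde
Product: 16 ene precursor (3α-OTES; 4β-Me; 5β-Me; 5α-prenyl; 10α-CH2CHO)
Conditions: Et3SiCl, imidazole, DMF, 0 °C
Reagents that add atoms: chlorotriethylsilane, CC[Si](Cl)(CC)CC
Why: Standard silylation of the secondary alcohol under conditions that leave the aldehyde alone, the TES group being chosen so that it can later be removed beside a TBS ether.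

Step 13
Reactants: 16 ene precursor
Product: 17 cis-decalin ene product (3α-OTES; 7β-isopropenyl; 8α-OH; 4β,5β-Me2; 10β-H)
Conditions: Me2AlCl (1.1 equiv, hexane), CH2Cl2, −78 → −40 °C; aqueous KNaC4H4O6 work-up
Reagents that add atoms: none
Why: Me2AlCl binds the C8 aldehyde, whose carbon is attacked by alkene carbon C7 while an allylic methyl hydrogen passes to oxygen in a concerted, asynchronous six-centre array, an intramolecular type 1 carbonyl-ene reaction whose closest known case is the Lewis-acid cyclisation of citronellal-type aldehydes to trans-2-isopropenylcyclohexanols. Ring B closes as a six-membered chair, exo with respect to both the C=O and the C=C bond. C7 is set by the equatorial placement of the emerging isopropenyl unit in that chair and C8 by the equatorial aldehyde oxygen, which gives 7β,8α (trans). The chair is dictated by ring A, which keeps OTES and the C4 methyl equatorial so that C6 leaves C5 equatorially and C9 leaves C10 axially, whereas the flipped ring A, which would lead to the 7α series, suffers a syn-diaxial OTES/C6 clash. Only the C7 configuration has to be right, because C8 is oxidised in step 14, and the methylaluminium reagent removes the proton that would otherwise open cationic pathways such as chloride capture or alkene migration.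

Step 14
Reactants: 17 cis-decalin ene product
Product: 18 ketone (3α-OTES; 7β-isopropenyl; 8-oxo)
Conditions: Dess–Martin periodinane (1.3 equiv), NaHCO3, CH2Cl2, 0 °C → rt
Reagents that add atoms: none
Why: Dess–Martin oxidation under bicarbonate buffer converts the carbinol to the ketone without acid or base strong enough to epimerise or conjugate the β,γ-unsaturated C7 centre, which should keep the configuration set in step 13.

Step 15
Reactants: 18 ketone
Product: 20 α-hydroxy ketone (3α-OTES; 7β-isopropenyl; 8-oxo; 9β-OH), via lithium enolate 19 (not isolated)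
Conditions: LiN(i-Pr)2 (1.2 equiv), THF, −78 °C; then 2-(phenylsulfonyl)-3-phenyloxaziridine (1.5 equiv), −78 °C; aqueous NH4Cl
Reagents that add atoms: 2-(phenylsulfonyl)-3-phenyloxaziridine, O=S(=O)(c1ccccc1)N1OC1c1ccccc1
Why: Kinetic deprotonation with the hindered amide base should take the less substituted C9 methylene and not the tertiary allylic C7–H, as with other 2-isopropenylcyclohexanones, and the enolate is then oxygenated by the N-sulfonyloxaziridine (enolate hydroxylation) on the convex β face because C4 of ring A is syn-axial to C9 on the α face, which gives the equatorial 9β-alcohol.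

Step 16
Reactants: 20 α-hydroxy ketone
Product: 21 9β-OTBS ketone (3α-OTES)
Conditions: t-BuMe2SiOTf (1.3 equiv), 2,6-lutidine, CH2Cl2, −78 → 0 °C
Reagents that add atoms: tert-butyldimethylsilyl trifluoromethanesulfonate, CC(C)(C)[Si](C)(C)OS(=O)(=O)C(F)(F)F
Why: A silyl triflate with 2,6-lutidine silylates the hindered ketol hydroxyl quickly at low temperature, and the weak hindered base should neither enolise the ketone nor isomerise the isopropenyl group.

Step 17
Reactants: 21 9β-OTBS ketone
Product: 22 3α-alcohol (9β-OTBS; 8-oxo; 7β-isopropenyl)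
Conditions: PPTS (0.2 equiv), MeOH/CH2Cl2 1:1, 0 °C → rt
Reagents that add atoms: none
Why: Acid-catalysed methanolysis removes a TES ether much faster than a secondary TBS ether, so only O3 should be freed.

Step 18
Reactants: 23 (R)-pent-4-en-2-ol; 24 angelic acid
Product: 26 (R)-pent-4-en-2-yl (Z)-2-methylbut-2-enoate, via mixed anhydride 25 (not isolated)
Conditions: 24, 2,4,6-Cl3C6H2COCl, Et3N, toluene, rt; then 23, 80 °C
Reagents that add atoms: none
Why: Yamaguchi-type esterification through the aroyl mixed anhydride without a nucleophilic catalyst is the established way to make angelates without Z to E isomerisation to the tiglate, and the carbinol centre is not involved in bond breaking and stays R.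

Step 19
Reactants: 26 (R)-pent-4-en-2-yl (Z)-2-methylbut-2-enoate; 27 acrylic acid
Product: 28 (2E,5R)-5-[(Z)-2-methylbut-2-enoyloxy]hex-2-enoic acid
Conditions: 27 (3 equiv), (H2IMes)(PCy3)Cl2Ru=CHPh (second-generation Grubbs catalyst, 5 mol%), CH2Cl2, 40 °C
Reagents that add atoms: none
Why: Olefin cross-metathesis of a terminal alkene with acrylic acid is selective because the electron-poor partner does not homodimerise, it gives the E-enoic acid, and the trisubstituted conjugated angelate alkene is inert to the ruthenium carbene.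

Step 20
Reactants: 22 3α-alcohol; 28 (2E,5R)-5-[(Z)-2-methylbut-2-enoyloxy]hex-2-enoic acid
Product: 30 9-O-TBS ether of the target, via mixed anhydride 29 (not isolated)
Conditions: 28 (1.5 equiv), 2,4,6-Cl3C6H2COCl, Et3N, toluene, rt; then 22, DMAP, rt
Reagents that add atoms: none
Why: In this Yamaguchi esterification DMAP attacks the mixed anhydride at the less hindered enoyl carbonyl and the acylpyridinium acylates the equatorial 3α-alcohol with retention at C3, under conditions mild enough for the angelate and the C7 centre.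

Step 21
Reactants: 30 9-O-TBS ether of the target
Product: 31 CNP0210874.1 (target)
Conditions: HF·pyridine, pyridine, THF, 0 °C → rt
Reagents that add atoms: none
Why: Buffered hydrogen fluoride–pyridine cleaves the Si–O bond at O9 (fluoride-driven desilylation) and should not affect the two esters, the enoate, the angelate or the epimerisable C7 centre.

**Compound list**

1 | but-3-yn-1-ol | C#CCCO | starting material
2 | tert-butyl(but-3-yn-1-yloxy)diphenylsilane | C#CCCO[Si](c1ccccc1)(c1ccccc1)C(C)(C)C | intermediate
3 | (E)-alkenylzirconocene chloride from 2 (cyclopentadienyl rings written σ-bonded) | Cl[Zr](/C=C/CCO[Si](c1ccccc1)(c1ccccc1)C(C)(C)C)(C1C=CC=C1)C1C=CC=C1 | intermediate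
4 | (E)-tert-butyl[(4-iodobut-3-en-1-yl)oxy]diphenylsilane | I/C=C/CCO[Si](c1ccccc1)(c1ccccc1)C(C)(C)C | intermediate
5 | (E)-tert-butyl(hex-3-en-5-yn-1-yloxy)diphenylsilane | C#C/C=C/CCO[Si](c1ccccc1)(c1ccccc1)C(C)(C)C | intermediate
6 | benzyl[(1E,3E)-6-(tert-butyldiphenylsilyloxy)hexa-1,3-dien-1-yl]dimethylsilane | C[Si](C)(Cc1ccccc1)/C=C/C=C/CCO[Si](c1ccccc1)(c1ccccc1)C(C)(C)C | intermediate
7 | tiglaldehyde, (E)-2-methylbut-2-enal | C/C=C(\C)C=O | starting material
8 | Diels–Alder aldehyde: cyclohex-1-ene with 3α-SiMe2Bn, 4β-Me, 5β-Me, 5α-CHO, 10α-CH2CH2OTBDPS | O=C[C@@]1(C)[C@H](C=C[C@@H]([Si](C)(C)Cc2ccccc2)[C@@H]1C)CCO[Si](c1ccccc1)(c1ccccc1)C(C)(C)C | intermediate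
9 | saturated ring A aldehyde (same substituents, C1–C2 single bond) | O=C[C@@]1(C)[C@H](CC[C@@H]([Si](C)(C)Cc2ccccc2)[C@@H]1C)CCO[Si](c1ccccc1)(c1ccccc1)C(C)(C)C | intermediate
10 | methyl enol ether, C5–CH=CH–OMe (E/Z mixture) | COC=C[C@@]1(C)[C@H](CC[C@@H]([Si](C)(C)Cc2ccccc2)[C@@H]1C)CCO[Si](c1ccccc1)(c1ccccc1)C(C)(C)C | intermediate
11 | homologated aldehyde, C5–CH2–CHO | O=CC[C@@]1(C)[C@H](CC[C@@H]([Si](C)(C)Cc2ccccc2)[C@@H]1C)CCO[Si](c1ccccc1)(c1ccccc1)C(C)(C)C | intermediate
12 | prenyl compound, C5–CH2CH=CMe2 | CC(C)=CC[C@@]1(C)[C@H](CC[C@@H]([Si](C)(C)Cc2ccccc2)[C@@H]1C)CCO[Si](c1ccccc1)(c1ccccc1)C(C)(C)C | intermediate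
13 | fluorosilane alcohol, 3α-SiMe2F, 10α-CH2CH2OH | CC(C)=CC[C@@]1(C)[C@H](CC[C@@H]([Si](C)(C)F)[C@@H]1C)CCO | intermediate
14 | diol, 3α-OH, 10α-CH2CH2OH, C5 prenyl | CC(C)=CC[C@@]1(C)[C@H](CC[C@@H](O)[C@@H]1C)CCO | intermediate
15 | hydroxy aldehyde, 3α-OH, 10α-CH2CHO | CC(C)=CC[C@@]1(C)[C@H](CC[C@@H](O)[C@@H]1C)CC=O | intermediate
16 | ene precursor, 3α-OTES, 5α-prenyl, 10α-CH2CHO | CC(C)=CC[C@@]1(C)[C@H](CC[C@@H](O[Si](CC)(CC)CC)[C@@H]1C)CC=O | intermediate
17 | cis-decalin ene product, 3α-OTES, 7β-isopropenyl, 8α-OH | C=C(C)[C@H]1C[C@@]2(C)[C@H](CC[C@@H](O[Si](CC)(CC)CC)[C@@H]2C)C[C@@H]1O | intermediate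
18 | 8-ketone, 3α-OTES, 7β-isopropenyl | C=C(C)[C@H]1C[C@@]2(C)[C@H](CC[C@@H](O[Si](CC)(CC)CC)[C@@H]2C)CC1=O | intermediate
19 | lithium C8–C9 enolate of 18 | C=C(C)[C@H]1C[C@@]2(C)[C@H](CC[C@@H](O[Si](CC)(CC)CC)[C@@H]2C)C=C1O[Li] | intermediate
20 | 9β-hydroxy-8-ketone, 3α-OTES | C=C(C)[C@H]1C[C@@]2(C)[C@H](CC[C@@H](O[Si](CC)(CC)CC)[C@@H]2C)[C@@H](O)C1=O | intermediate
21 | 9β-OTBS-8-ketone, 3α-OTES | C=C(C)[C@H]1C[C@@]2(C)[C@H](CC[C@@H](O[Si](CC)(CC)CC)[C@@H]2C)[C@@H](O[Si](C)(C)C(C)(C)C)C1=O | intermediate
22 | 3α-alcohol, 9β-OTBS-8-ketone | C=C(C)[C@H]1C[C@@]2(C)[C@H](CC[C@@H](O)[C@@H]2C)[C@@H](O[Si](C)(C)C(C)(C)C)C1=O | intermediate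
23 | (R)-pent-4-en-2-ol | C[C@@H](O)CC=C | starting material
24 | angelic acid, (Z)-2-methylbut-2-enoic acid | C/C=C(/C)C(=O)O | starting material
25 | angelic 2,4,6-trichlorobenzoic anhydride | C/C=C(/C)C(=O)OC(=O)c1c(Cl)cc(Cl)cc1Cl | intermediate
26 | (R)-pent-4-en-2-yl (Z)-2-methylbut-2-enoate | C=CC[C@@H](C)OC(=O)/C(C)=C\C | intermediate
27 | acrylic acid | C=CC(=O)O | starting material
28 | (2E,5R)-5-[(Z)-2-methylbut-2-enoyloxy]hex-2-enoic acid | OC(=O)/C=C/C[C@@H](C)OC(=O)/C(C)=C\C | intermediate
29 | mixed anhydride of 28 with 2,4,6-trichlorobenzoic acid | O=C(OC(=O)c1c(Cl)cc(Cl)cc1Cl)/C=C/C[C@@H](C)OC(=O)/C(C)=C\C | intermediate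
30 | 9-O-TBS ether of the target | C=C(C)[C@H]1C[C@@]2(C)[C@H](CC[C@@H](OC(=O)/C=C/C[C@@H](C)OC(=O)/C(C)=C\C)[C@@H]2C)[C@@H](O[Si](C)(C)C(C)(C)C)C1=O | intermediate
31 | CNP0210874.1: 3α-[(2E,5R)-5-(angeloyloxy)hex-2-enoyloxy]-9β-hydroxy-7β-isopropenyl-4β,5β-dimethyl-cis-decalin-8-one | C=C(C)[C@H]1C[C@@]2(C)[C@H](CC[C@@H](OC(=O)/C=C/C[C@@H](C)OC(=O)/C(C)=C\C)[C@@H]2C)[C@@H](O)C1=O | target

**Step count and risk**

Total step count: 21. Longest linear sequence: 19 (steps 1–17, 20, 21).

Step 5 (Diels–Alder). What may go wrong: the cycloaddition of the α,β-disubstituted enal with the 1,4-disubstituted dienylsilane may be slow, which leaves time for protodesilylation or oligomerisation of the diene, and enantiofacial or endo selectivity may erode. Fallback, setting out from 6 and 7: the cycloaddition is run with an achiral Lewis acid (Me2AlCl, CH2Cl2, −78 → −20 °C), which should give 8 together with its mirror image, ent-8 F1. The racemic aldehyde is condensed with (1S,2S)-N,N'-dimethyl-1,2-diphenylethane-1,2-diamine (4 Å molecular sieves, Et2O) to give two diastereomeric imidazolidines, the aminal of 8 F2 and the aminal of ent-8 F3, which are separated by chromatography. Mild hydrolysis of F2 (dilute aqueous HCl, Et2O, 0 °C) returns the route to 8 as one enantiomer, and the diamine is recovered.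

Step 13 (carbonyl-ene). What may go wrong: the reaction may leak from the concerted ene path into the stepwise cationic manifold (chloride capture, alkene migration), or the ring may close through the flipped ring A chair and deliver the C7 epimer. Fallback, setting out from 16: the cationic manifold is used on purpose. SnCl4 (CH2Cl2, −78 °C) should give, by attack of C7 on the activated aldehyde through the same chair and chloride capture of the tertiary cation, the tertiary chloride 7β-(2-chloropropan-2-yl)-8α-ol F4. Dehydrochlorination toward the methyl group with a bulky base (KOC(CH3)3, DMSO, rt, Hofmann-type E2) then gives 17, where the route is rejoined.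

Step 15 (C9 hydroxylation). What may go wrong: deprotonation may stray to the allylic C7–H, the lithium enolate may add to the sulfonimine formed from the oxidant, or the oxidant may approach the concave α face. Fallback, setting out from 18: the kinetic enolate is trapped with Me3SiCl present in the flask (LiN(i-Pr)2, Me3SiCl, THF, −78 °C) as the trimethylsilyl enol ether F5, whose regiochemistry can be checked and purified. Epoxidation with dimethyldioxirane (acetone/CH2Cl2, −78 → 0 °C, Rubottom oxidation) is a concerted addition without axial-attack bias and should take the convex β face; after silyl migration it gives the 9β-trimethylsilyloxy ketone F6. Citric acid in methanol (0 °C) frees the alcohol and rejoins the route at 20.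

Further compounds
F1 | step 5 | ent-8, mirror image of the Diels–Alder aldehyde | O=C[C@]1(C)[C@@H](C=C[C@H]([Si](C)(C)Cc2ccccc2)[C@H]1C)CCO[Si](c1ccccc1)(c1ccccc1)C(C)(C)C
F2 | step 5 | aminal of 8 with (1S,2S)-N,N'-dimethyl-1,2-diphenylethane-1,2-diamine | CN1[C@@H](c2ccccc2)[C@H](c2ccccc2)N(C)C1[C@@]3(C)[C@H](C=C[C@@H]([Si](C)(C)Cc4ccccc4)[C@@H]3C)CCO[Si](c5ccccc5)(c6ccccc6)C(C)(C)C
F3 | step 5 | aminal of ent-8 with the same diamine | CN1[C@@H](c2ccccc2)[C@H](c2ccccc2)N(C)C1[C@]3(C)[C@@H](C=C[C@H]([Si](C)(C)Cc4ccccc4)[C@H]3C)CCO[Si](c5ccccc5)(c6ccccc6)C(C)(C)C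
F4 | step 13 | tertiary chloride, 7β-(2-chloropropan-2-yl)-8α-ol, 3α-OTES | CC(C)(Cl)[C@H]1C[C@@]2(C)[C@H](CC[C@@H](O[Si](CC)(CC)CC)[C@@H]2C)C[C@@H]1O
F5 | step 15 | trimethylsilyl C8–C9 enol ether of 18 | C=C(C)[C@H]1C[C@@]2(C)[C@H](CC[C@@H](O[Si](CC)(CC)CC)[C@@H]2C)C=C1O[Si](C)(C)C
F6 | step 15 | 9β-trimethylsilyloxy-8-ketone, 3α-OTES | C=C(C)[C@H]1C[C@@]2(C)[C@H](CC[C@@H](O[Si](CC)(CC)CC)[C@@H]2C)[C@@H](O[Si](C)(C)C)C1=O
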